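Cuts, in retrosynthetic order: the ester C–O bond of the ferulate; the C4–C4a bond of pyran ring B; the terminal alkyne carbon (ethynyl back to formyl back to vinyl); the O1–C2 ether bond.
Forward: benzene ring A is bought as acetovanillone 1; its phenol oxygen is joined to C2 of isoprene monoepoxide 2 by palladium-catalysed allylic etherification; the vinyl group is turned into the ethynyl group C3≡C4; ring B then closes by gold-catalysed cycloisomerization; the ferulate chain is attached last.
What makes the closure possible: in ring A, C4a is the only unsubstituted carbon ortho to O1 (C8 bears OMe; the acetyl group sits on C6, para to O1 and meta to C4a), so the O1 lone pair activates exactly this carbon; C2 is quaternary, which holds the alkyne over C4a; the alkyne already has the oxidation level of the C3=C4 alkene, so no activating group, tether or halogen has to be put in and taken out.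
Stereochemistry: the single stereocentre C2 (R) is set in step 1 by the chiral diphosphine on palladium (dynamic kinetic asymmetric transformation of racemic 2); every later step, the ring closure included, leaves the four bonds of C2 intact.

Key step: step 5

Remark: the (S,S) antipode of the ligand is assumed to lead to the R ether, by analogy with other pronucleophiles delivered to vinyl epoxides under this catalyst; the configuration of 3 is to be confirmed (Mosher ester, or comparison with 7 made by the chiral-pool fallback), and the (R,R) ligand is used instead if the sense is opposite.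

Step 1
Reactants: 1 acetovanillone (1-(4-hydroxy-3-methoxyphenyl)ethan-1-one); 2 racemic isoprene monoepoxide (2-methyl-2-vinyloxirane)
Product: 3 1-(4-{[(2R)-1-hydroxy-2-methylbut-3-en-2-yl]oxy}-3-methoxyphenyl)ethan-1-one
Conditions: Pd2(dba)3·CHCl3 (1 mol %), (S,S)-DACH-phenyl Trost ligand [(1S,2S)-N,N′-bis(2-diphenylphosphinobenzoyl)cyclohexane-1,2-diamine] (3 mol %), CH2Cl2, rt, 2 added slowly
Reagents that add atoms: none
Why: Zerovalent palladium opens both enantiomers of 2 to rapidly interconverting π-allyl zwitterions, the phenol protonates the alkoxide and the phenoxide is delivered to the adjacent tertiary terminus inside the chiral pocket of the ligand (asymmetric Tsuji–Trost allylic etherification run as a dynamic kinetic asymmetric transformation), which should give the branched ether and set C2 as R.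

Step 2
Reactants: 3 1-(4-{[(2R)-1-hydroxy-2-methylbut-3-en-2-yl]oxy}-3-methoxyphenyl)ethan-1-one
Product: 4 1-(4-{[(2R)-1-[(tert-butyldimethylsilyl)oxy]-2-methylbut-3-en-2-yl]oxy}-3-methoxyphenyl)ethan-1-one
Conditions: TBSCl, imidazole, DMF, rt
Reagents that add atoms: tert-butyldimethylsilyl chloride (TBSCl), CC(C)(C)[Si](C)(C)Cl
Why: Imidazole-promoted silyl ether formation on the primary alcohol masks the hydroxyl group against hemiacetal formation and retro-aldol cleavage in steps 3 and 4 and against 5-endo attack on the gold-activated alkyne in step 5.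

Step 3
Reactants: 4 1-(4-{[(2R)-1-[(tert-butyldimethylsilyl)oxy]-2-methylbut-3-en-2-yl]oxy}-3-methoxyphenyl)ethan-1-one
Product: 6 (2S)-2-(4-acetyl-2-methoxyphenoxy)-3-[(tert-butyldimethylsilyl)oxy]-2-methylpropanal, via secondary ozonide 5 (not isolated)
Conditions: O3, CH2Cl2, −78 °C (Sudan red end point); PPh3, −78 °C to rt
Reagents that add atoms: ozone, [O-][O+]=O
Why: Ozonolysis (1,3-dipolar cycloaddition, cycloreversion and recombination to the secondary ozonide, then reductive cleavage by the phosphine) cuts the only C=C bond, which is far more reactive toward ozone than the acetyl-deactivated arene, and the aldehyde formed has no α-hydrogen, so C2 cannot epimerize (the descriptor changes to S only because CHO outranks CH2OSi).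

Step 4
Reactants: 6 (2S)-2-(4-acetyl-2-methoxyphenoxy)-3-[(tert-butyldimethylsilyl)oxy]-2-methylpropanal
Product: 7 1-(4-{[(2R)-1-[(tert-butyldimethylsilyl)oxy]-2-methylbut-3-yn-2-yl]oxy}-3-methoxyphenyl)ethan-1-one
Conditions: dimethyl (1-diazo-2-oxopropyl)phosphonate, K2CO3, MeOH, 0 °C to rt
Reagents that add atoms: dimethyl (1-diazo-2-oxopropyl)phosphonate (Ohira–Bestmann reagent), CC(=O)C(=[N+]=[N-])P(=O)(OC)OC
Why: Ohira–Bestmann homologation (Seyferth–Gilbert type: addition of the diazophosphonate anion, loss of dimethyl phosphate and N2, 1,2-hydride shift of the alkylidene carbene) converts the activated α-aryloxy aldehyde into the terminal alkyne under carbonate base that should leave the methyl ketone, the silyl ether and the quaternary centre untouched.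

Step 5
Reactants: 7 1-(4-{[(2R)-1-[(tert-butyldimethylsilyl)oxy]-2-methylbut-3-yn-2-yl]oxy}-3-methoxyphenyl)ethan-1-one
Product: 8 1-[(2R)-2-{[(tert-butyldimethylsilyl)oxy]methyl}-8-methoxy-2-methyl-2H-chromen-6-yl]ethan-1-one
Conditions: Ph3PAuNTf2 (3 mol %), 4 Å MS, CH2Cl2, rt
Reagents that add atoms: none
Why: The cationic monovalent gold centre binds the terminal alkyne of 7, the ring A carbon ortho to the ether oxygen (the future C4a) attacks the terminal alkyne carbon anti to gold, the arenium ion loses its proton and protodeauration of the vinylgold species releases the cis C3=C4 alkene and the catalyst, so the step is an isomerization that needs no prior halogenation of the arene. The closest known reaction type is the gold- or platinum-catalysed intramolecular hydroarylation (cycloisomerization) of aryl propargyl ethers to 2H-chromenes, which tolerates 1,1-disubstituted propargyl groups and acyl-substituted arenes. Pyran ring B is closed in the 6-endo-dig mode. No new stereocentre is formed, and C2 should keep its R configuration because none of its four bonds is broken, in contrast to the thermal propargyl Claisen and electrocyclization sequence, which would cleave the O1–C2 bond and pass through a planar ortho-quinone methide. The step needs site selectivity on the arene and 6-endo over 5-exo selectivity: C8 is blocked by the methoxy group and C4a lies ortho to O1 and meta to the acetyl group, the unsubstituted alkyne terminus favours attack at the distal carbon, and the quaternary C2 holds the alkyne over C4a. The silyl ether is too poor a nucleophile to add 5-endo to the activated alkyne, and molecular sieves exclude the water that would hydrate it.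

Step 6
Reactants: 8 1-[(2R)-2-{[(tert-butyldimethylsilyl)oxy]methyl}-8-methoxy-2-methyl-2H-chromen-6-yl]ethan-1-one
Product: 9 1-[(2R)-2-(hydroxymethyl)-8-methoxy-2-methyl-2H-chromen-6-yl]ethan-1-one
Conditions: TBAF, AcOH, THF, 0 °C to rt
Reagents that add atoms: none
Why: Fluoride-induced desilylation, buffered with acetic acid so that no alkoxide builds up next to the methyl ketone, should free the primary alcohol without touching the chromene.

Step 7
Reactants: 9 1-[(2R)-2-(hydroxymethyl)-8-methoxy-2-methyl-2H-chromen-6-yl]ethan-1-one; 10 O-acetylferulic acid ((E)-3-(4-acetoxy-3-methoxyphenyl)prop-2-enoic acid)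
Product: 12 [(2R)-6-acetyl-8-methoxy-2-methyl-2H-chromen-2-yl]methyl (E)-3-(4-acetoxy-3-methoxyphenyl)prop-2-enoate, via acid chloride 11 (not isolated)
Conditions: 10, (COCl)2, DMF (cat.), CH2Cl2, 0 °C to rt, evaporation; then 9, Et3N, DMAP (cat.), CH2Cl2, 0 °C to rt
Reagents that add atoms: none
Why: Acyl transfer from the acid chloride to the primary alcohol under DMAP catalysis (nucleophilic acyl substitution) forms the ester without any substitution at the neopentyl-type carbon and with the E alkene intact, the phenol being masked as its acetate so that it cannot compete as a nucleophile.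

Step 8
Reactants: 12 [(2R)-6-acetyl-8-methoxy-2-methyl-2H-chromen-2-yl]methyl (E)-3-(4-acetoxy-3-methoxyphenyl)prop-2-enoate
Product: 13 [(2R)-6-acetyl-8-methoxy-2-methyl-2H-chromen-2-yl]methyl (E)-3-(4-hydroxy-3-methoxyphenyl)prop-2-enoate (target)
Conditions: pyrrolidine (2 equiv), CH2Cl2/EtOH, 0 °C; dilute aqueous HCl work-up
Reagents that add atoms: none
Why: Aminolysis of the aryl acetate by pyrrolidine is much faster than attack on the alkyl cinnamate ester or the ketone because the phenoxide is by far the better leaving group, which should release the free phenol of the target chemoselectively.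

Compound list
1 | acetovanillone, 1-(4-hydroxy-3-methoxyphenyl)ethan-1-one | CC(=O)c1ccc(O)c(OC)c1 | starting material
2 | racemic isoprene monoepoxide, 2-methyl-2-vinyloxirane | CC1(C=C)CO1 | starting material
3 | 1-(4-{[(2R)-1-hydroxy-2-methylbut-3-en-2-yl]oxy}-3-methoxyphenyl)ethan-1-one | OC[C@@](Oc1ccc(C(C)=O)cc1OC)(C)C=C | intermediate
4 | 1-(4-{[(2R)-1-[(tert-butyldimethylsilyl)oxy]-2-methylbut-3-en-2-yl]oxy}-3-methoxyphenyl)ethan-1-one | CC(C)(C)[Si](C)(C)OC[C@@](Oc1ccc(C(C)=O)cc1OC)(C)C=C | intermediate
5 | secondary ozonide of 4, 1-(4-{[(2S)-1-[(tert-butyldimethylsilyl)oxy]-2-(1,2,4-trioxolan-3-yl)propan-2-yl]oxy}-3-methoxyphenyl)ethan-1-one (both epimers at the trioxolane carbon) | CC(C)(C)[Si](C)(C)OC[C@@](Oc1ccc(C(C)=O)cc1OC)(C)C1OCOO1 | intermediate (not isolated)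
6 | (2S)-2-(4-acetyl-2-methoxyphenoxy)-3-[(tert-butyldimethylsilyl)oxy]-2-methylpropanal | CC(C)(C)[Si](C)(C)OC[C@@](Oc1ccc(C(C)=O)cc1OC)(C)C=O | intermediate
7 | 1-(4-{[(2R)-1-[(tert-butyldimethylsilyl)oxy]-2-methylbut-3-yn-2-yl]oxy}-3-methoxyphenyl)ethan-1-one | CC(C)(C)[Si](C)(C)OC[C@@](Oc1ccc(C(C)=O)cc1OC)(C)C#C | intermediate
8 | 1-[(2R)-2-{[(tert-butyldimethylsilyl)oxy]methyl}-8-methoxy-2-methyl-2H-chromen-6-yl]ethan-1-one | CC(C)(C)[Si](C)(C)OC[C@@]1(C)C=Cc2cc(C(C)=O)cc(OC)c2O1 | intermediate
9 | 1-[(2R)-2-(hydroxymethyl)-8-methoxy-2-methyl-2H-chromen-6-yl]ethan-1-one | OC[C@@]1(C)C=Cc2cc(C(C)=O)cc(OC)c2O1 | intermediate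
10 | O-acetylferulic acid, (E)-3-(4-acetoxy-3-methoxyphenyl)prop-2-enoic acid | CC(=O)Oc1ccc(/C=C/C(=O)O)cc1OC | starting material
11 | (E)-3-(4-acetoxy-3-methoxyphenyl)prop-2-enoyl chloride | CC(=O)Oc1ccc(/C=C/C(=O)Cl)cc1OC | intermediate (not isolated)
12 | [(2R)-6-acetyl-8-methoxy-2-methyl-2H-chromen-2-yl]methyl (E)-3-(4-acetoxy-3-methoxyphenyl)prop-2-enoate | CC(=O)Oc1ccc(/C=C/C(=O)OC[C@@]2(C)C=Cc3cc(C(C)=O)cc(OC)c3O2)cc1OC | intermediate
13 | [(2R)-6-acetyl-8-methoxy-2-methyl-2H-chromen-2-yl]methyl (E)-3-(4-hydroxy-3-methoxyphenyl)prop-2-enoate | COc1cc(/C=C/C(=O)OC[C@@]2(C)C=Cc3cc(C(C)=O)cc(OC)c3O2)ccc1O | target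

Total step count: 8. Longest linear sequence: 8 steps (1 and 2 to 13).

Steps most likely to fail

Step 1. Attack of the hindered ortho-methoxy phenoxide at the tertiary allyl terminus may be slow enough for palladium to re-ionize the electron-poor aryl ether already formed, so that the branched ether drifts to the linear one and enantiomeric purity erodes; the sense of induction may also differ from the assumed one. The fallback replaces catalytic asymmetric etherification by a chiral-pool route with nucleophilic aromatic substitution. It sets out from none of the numbered compounds, since purchased (R)-2-methylglycidol and 4-fluoro-3-methoxybenzonitrile take the place of 1 and 2, and it comes back to the route at 7. The epoxide is opened at its CH2 carbon by sodium 4-methoxybenzyl oxide (4-methoxybenzyl alcohol, NaH, DMF, 60 °C) to give (2R)-3-[(4-methoxybenzyl)oxy]-2-methylpropane-1,2-diol F1. Parikh–Doering oxidation of the primary alcohol (SO3·pyridine, DMSO, iPr2NEt) gives (2S)-2-hydroxy-3-[(4-methoxybenzyl)oxy]-2-methylpropanal F2. Ohira–Bestmann homologation as in step 4 gives (2R)-1-[(4-methoxybenzyl)oxy]-2-methylbut-3-yn-2-ol F3. Its potassium alkoxide (KN(SiMe3)2, THF/DMF, 0 to 50 °C) displaces fluoride from 4-fluoro-3-methoxybenzonitrile, with no bond at the stereocentre broken, to give 3-methoxy-4-({(2R)-1-[(4-methoxybenzyl)oxy]-2-methylbut-3-yn-2-yl}oxy)benzonitrile F4. MeMgBr (3 equiv, THF, 50 °C) adds to the nitrile to give 1-[3-methoxy-4-({(2R)-1-[(4-methoxybenzyl)oxy]-2-methylbut-3-yn-2-yl}oxy)phenyl]ethan-1-imine F5, which is hydrolysed without isolation (aqueous HCl) to 1-[3-methoxy-4-({(2R)-1-[(4-methoxybenzyl)oxy]-2-methylbut-3-yn-2-yl}oxy)phenyl]ethan-1-one F6. DDQ (CH2Cl2/H2O) removes the benzylic ether to give 1-(4-{[(2R)-1-hydroxy-2-methylbut-3-yn-2-yl]oxy}-3-methoxyphenyl)ethan-1-one F7, and silylation as in step 2 gives 7.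

Step 5. The cationic gold may ionize the tertiary propargylic C–O bond (loss of the aryloxide or erosion of the R configuration), closure may go 5-exo to a 3-methylene-2,3-dihydrobenzofuran, or traces of water may hydrate the alkyne. The fallback closes ring B at C3=C4 by olefin metathesis instead of at C4–C4a. It sets out from 1 and comes back to the route at 8. O-Allylation (allyl bromide, K2CO3, acetone, reflux) gives 1-[3-methoxy-4-(prop-2-en-1-yloxy)phenyl]ethan-1-one F8. Aromatic Claisen rearrangement (N,N-diethylaniline, 190 °C) moves the allyl group to the only free ortho carbon to give 1-[4-hydroxy-3-methoxy-5-(prop-2-en-1-yl)phenyl]ethan-1-one F9. Alkene isomerization (RuHCl(CO)(PPh3)3, toluene, 80 °C) gives 1-{4-hydroxy-3-methoxy-5-[(1E)-prop-1-en-1-yl]phenyl}ethan-1-one F10. Etherification with 2 under the conditions of step 1 gives 1-(4-{[(2R)-1-hydroxy-2-methylbut-3-en-2-yl]oxy}-3-methoxy-5-[(1E)-prop-1-en-1-yl]phenyl)ethan-1-one F11, and silylation as in step 2 gives 1-(4-{[(2R)-1-[(tert-butyldimethylsilyl)oxy]-2-methylbut-3-en-2-yl]oxy}-3-methoxy-5-[(1E)-prop-1-en-1-yl]phenyl)ethan-1-one F12. Ring-closing metathesis (second-generation Grubbs catalyst, CH2Cl2, 40 °C) with loss of propene gives 8.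

Step 4. Addition of the diazophosphonate anion to the neopentyl-type aldehyde may be slow, so that attack at the methyl ketone or methanolysis of the silyl ether competes. The fallback uses olefination and β-elimination instead of diazo homologation. It sets out from 6 and comes back to the route at 7. Stork–Zhao olefination ((iodomethyl)triphenylphosphonium iodide, NaN(SiMe3)2, THF, −78 °C) gives 1-(4-{[(2R,3Z)-1-[(tert-butyldimethylsilyl)oxy]-4-iodo-2-methylbut-3-en-2-yl]oxy}-3-methoxyphenyl)ethan-1-one F13. Anti elimination of HI with NaN(SiMe3)2 (2.5 equiv, THF, −78 to −20 °C; the ketone is carried as its enolate and returns on work-up) gives 7.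

Further compounds
F1 | step 1 | (2R)-3-[(4-methoxybenzyl)oxy]-2-methylpropane-1,2-diol | COc1ccc(COC[C@@](O)(C)CO)cc1
F2 | step 1 | (2S)-2-hydroxy-3-[(4-methoxybenzyl)oxy]-2-methylpropanal | COc1ccc(COC[C@@](O)(C)C=O)cc1
F3 | step 1 | (2R)-1-[(4-methoxybenzyl)oxy]-2-methylbut-3-yn-2-ol | COc1ccc(COC[C@@](O)(C)C#C)cc1
F4 | step 1 | 3-methoxy-4-({(2R)-1-[(4-methoxybenzyl)oxy]-2-methylbut-3-yn-2-yl}oxy)benzonitrile | COc1ccc(COC[C@@](Oc2ccc(C#N)cc2OC)(C)C#C)cc1
F5 | step 1 | 1-[3-methoxy-4-({(2R)-1-[(4-methoxybenzyl)oxy]-2-methylbut-3-yn-2-yl}oxy)phenyl]ethan-1-imine (not isolated) | COc1ccc(COC[C@@](Oc2ccc(C(C)=N)cc2OC)(C)C#C)cc1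
F6 | step 1 | 1-[3-methoxy-4-({(2R)-1-[(4-methoxybenzyl)oxy]-2-methylbut-3-yn-2-yl}oxy)phenyl]ethan-1-one | COc1ccc(COC[C@@](Oc2ccc(C(C)=O)cc2OC)(C)C#C)cc1
F7 | step 1 | 1-(4-{[(2R)-1-hydroxy-2-methylbut-3-yn-2-yl]oxy}-3-methoxyphenyl)ethan-1-one | OC[C@@](Oc1ccc(C(C)=O)cc1OC)(C)C#C
F8 | step 5 | 1-[3-methoxy-4-(prop-2-en-1-yloxy)phenyl]ethan-1-one | C=CCOc1ccc(C(C)=O)cc1OC
F9 | step 5 | 1-[4-hydroxy-3-methoxy-5-(prop-2-en-1-yl)phenyl]ethan-1-one | C=CCc1cc(C(C)=O)cc(OC)c1O
F10 | step 5 | 1-{4-hydroxy-3-methoxy-5-[(1E)-prop-1-en-1-yl]phenyl}ethan-1-one | C/C=C/c1cc(C(C)=O)cc(OC)c1O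
F11 | step 5 | 1-(4-{[(2R)-1-hydroxy-2-methylbut-3-en-2-yl]oxy}-3-methoxy-5-[(1E)-prop-1-en-1-yl]phenyl)ethan-1-one | OC[C@@](Oc1c(/C=C/C)cc(C(C)=O)cc1OC)(C)C=C
F12 | step 5 | 1-(4-{[(2R)-1-[(tert-butyldimethylsilyl)oxy]-2-methylbut-3-en-2-yl]oxy}-3-methoxy-5-[(1E)-prop-1-en-1-yl]phenyl)ethan-1-one | CC(C)(C)[Si](C)(C)OC[C@@](Oc1c(/C=C/C)cc(C(C)=O)cc1OC)(C)C=C
F13 | step 4 | 1-(4-{[(2R,3Z)-1-[(tert-butyldimethylsilyl)oxy]-4-iodo-2-methylbut-3-en-2-yl]oxy}-3-methoxyphenyl)ethan-1-one | CC(C)(C)[Si](C)(C)OC[C@@](Oc1ccc(C(C)=O)cc1OC)(C)/C=C\I
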